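**Plan**
- Chroman numbering is used: O1, CMe2 = C2, carbinol C3, CH2 = C4, acyl on C6. The retrosynthesis first cuts C6–C(=O) into an aryllithium and a cinnamoyl Weinreb amide. It then traces C3–OH back to C3–Si, and last opens the dihydropyran at C4–C3 and O1–C2.
- Enabling feature: C4 is an unsubstituted benzylic CH2 on C4a, next to the O1-bearing C8a. O1–C8a–C4a–C4 is therefore a masked o-quinone methide (4π), and C3–C2 is a masked isobutenyl 2π unit.
- An enol ether would put its oxygen on C2, so the alkene carries silicon on the future C3 as a stand-in for OH. Silicon bears a benzyl group so that fluoride can unmask it, because an electrophilic unmasking reagent would attack the phloroglucinol ring.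
- Forward order: phloroglucinaldehyde supplies ring A, and the cycloaddition builds the pyran, the only ring made. Silicon is then exchanged for oxygen, and ring B arrives with the cinnamoyl chain at C6, its E alkene set by a Horner–Wadsworth–Emmons reaction.
- Stereochemistry: C3 is the only stereocentre. The chiral counter-anion sets it in the cycloaddition, and it passes from Si to O with retention.

Key step: step 4

Assumption: the sense of induction of the confined acid cannot be derived for this new substrate pair, so step 4 uses whichever of the two available catalyst antipodes delivers (R)-8.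

Step 1
Reactants: 1 2,4,6-trihydroxybenzaldehyde
Product: 2 2-hydroxy-4,6-bis(methoxymethoxy)benzaldehyde
Conditions: MOMCl (2.2 equiv), i-Pr2NEt (3 equiv), CH2Cl2, 0 °C to rt
Reagents that add atoms: chloromethyl methyl ether (MOMCl), COCCl
Why: O-alkylation of phenols (MOM acetal formation): the 4-OH and one ortho OH react, while the remaining ortho phenol is hydrogen-bonded to the formyl oxygen and stays free at this stoichiometry.

Step 2
Reactants: 2 2-hydroxy-4,6-bis(methoxymethoxy)benzaldehyde
Product: 3 2-(hydroxymethyl)-3,5-bis(methoxymethoxy)phenol
Conditions: NaBH4, THF–MeOH, 0 °C; aq. NH4Cl quench; used promptly, Et3N-deactivated silica if purified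
Reagents that add atoms: none
Why: Borohydride reduction of an aldehyde; MOM acetals are inert to hydride, and the low temperature and non-acidic quench keep the easily ionised trioxygenated benzylic alcohol from losing water early.

Step 3
Reactants: 4 2-methylprop-1-enylmagnesium bromide (commercial THF solution); 5 benzylchlorodimethylsilane
Product: 6 benzyldimethyl(2-methylprop-1-enyl)silane
Conditions: THF, 0 °C to rt
Reagents that add atoms: none
Why: Nucleophilic substitution at silicon by an alkenyl Grignard reagent, the standard route to vinylsilanes; the Si–benzyl group withstands acid and is later cleaved by fluoride.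

Step 4
Reactants: 3 2-(hydroxymethyl)-3,5-bis(methoxymethoxy)phenol; 6 benzyldimethyl(2-methylprop-1-enyl)silane
Product: 8 benzyl[(3R)-5,7-bis(methoxymethoxy)-2,2-dimethylchroman-3-yl]dimethylsilane, via o-quinone methide 7 (not isolated)
Conditions: IDPi [imidodiphosphorimidate from two like-configured 3,3'-bis(3,5-(CF3)2C6H3)-BINOL units, N-triflyl groups] (5 mol %, of the appropriate hand for (R)-8), 6 (5 equiv), 5 Å MS, toluene, −20 °C, 3 added by syringe pump over 12 h
Reagents that add atoms: none
Why: Proposed new method: the acid ionises the trioxygenated benzylic alcohol of 3, which needs far less acidity than cleavage of the MOM acetals, and holds o-quinone methide 7 by a hydrogen bond to its oxygen inside the chiral pocket; the methide carbon (C4) then bonds to the silicon-bearing alkene carbon (C3) while the quinone methide oxygen (O1) closes on the dimethyl-substituted carbon (C2) in one asynchronous, suprafacial inverse-demand oxa-[4+2] addition driven by rearomatisation. The closest known reaction types are Brønsted-acid-catalysed asymmetric hetero-Diels–Alder additions of o-quinone methides to styrenes, enol ethers and tethered trisubstituted alkenes, and thermal additions of phloroglucinol-derived quinone methides to unactivated alkenes; a vinylsilane has not served as the 2π partner. The dihydropyran arises as the six-membered ring of the cycloaddition itself, so five- and six-membered closure do not compete. C3 is the only new stereocentre, and its configuration depends solely on which face of the prochiral alkene carbon the confined counter-anion lets approach C4; there is no E/Z issue because C2 carries two methyl groups. Regiochemistry needs the positive charge to build up on C2, which its tertiary nature and the β-silicon secure, and the single free phenol in 3 allows only one quinone methide. Chemoselectivity is the weak point: slow addition of 3 into excess 6 counters self-alkylation of the electron-rich ring, and loss of silicon to the achiral prenylphenol is countered by the non-nucleophilic anion, the sieves and a transition-state geometry in which the C–Si bond lies near the nodal plane of the developing cation until O1 has closed.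

Step 5
Reactants: 8 benzyl[(3R)-5,7-bis(methoxymethoxy)-2,2-dimethylchroman-3-yl]dimethylsilane
Product: 10 (3R)-5,7-bis(methoxymethoxy)-2,2-dimethylchroman-3-ol, via silanol 9 (not isolated)
Conditions: TBAF (1 M in THF, 2 equiv), THF, 0 °C, 15 min; then KHCO3, 30% aq. H2O2, MeOH, 0 °C to rt
Reagents that add atoms: hydrogen peroxide, OO
Why: Tamao–Fleming oxidation in its benzyldimethylsilyl form: fluoride cleaves Si–benzyl to silanol 9, hydroperoxide adds to silicon and C3 migrates from Si to O with retention, so (R)-8 should give (R)-10, with no electrophile present to attack the electron-rich ring and the MOM ethers stable to the mildly basic medium.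

Step 6
Reactants: 10 (3R)-5,7-bis(methoxymethoxy)-2,2-dimethylchroman-3-ol
Product: 11 [(3R)-5,7-bis(methoxymethoxy)-2,2-dimethylchroman-3-yl]oxy(triethyl)silane
Conditions: TESCl, imidazole, DMAP (cat.), DMF, rt
Reagents that add atoms: chlorotriethylsilane (TESCl), CC[Si](Cl)(CC)CC
Why: Imidazole-promoted silyl ether formation; the chloride is used because silyl triflates attack aryl MOM ethers, and TES fits the neopentyl-type carbinol, survives n-BuLi and falls with acid in the last step.

Step 7
Reactants: 12 4-(methoxymethoxy)benzaldehyde; 13 diethyl {2-[methoxy(methyl)amino]-2-oxoethyl}phosphonate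
Product: 14 (E)-N-methoxy-3-[4-(methoxymethoxy)phenyl]-N-methylprop-2-enamide
Conditions: NaH, THF, 0 °C to rt
Reagents that add atoms: none
Why: Horner–Wadsworth–Emmons olefination with a stabilised amide phosphonate, which should deliver the E alkene with an aromatic aldehyde.

Step 8
Reactants: 11 [(3R)-5,7-bis(methoxymethoxy)-2,2-dimethylchroman-3-yl]oxy(triethyl)silane; 14 (E)-N-methoxy-3-[4-(methoxymethoxy)phenyl]-N-methylprop-2-enamide
Product: 16 (E)-1-[(3R)-5,7-bis(methoxymethoxy)-2,2-dimethyl-3-(triethylsilyloxy)chroman-6-yl]-3-[4-(methoxymethoxy)phenyl]prop-2-en-1-one, via aryllithium 15 (not isolated)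
Conditions: n-BuLi (1.05 equiv), TMEDA, THF, −78 to 0 °C; then 14, −78 to −20 °C; AcOH quench at −78 °C
Reagents that add atoms: none
Why: Directed ortho-metalation followed by Weinreb ketone synthesis: C6–H lies between two chelating MOM ethers and should be removed in preference to C8–H, which has only one, and the aryllithium adds 1,2 to the unsaturated N-methoxy-N-methylamide, with lithium chelation stopping the reaction at the ketone level; C3 and the alkene geometry are untouched.

Step 9
Reactants: 16 (E)-1-[(3R)-5,7-bis(methoxymethoxy)-2,2-dimethyl-3-(triethylsilyloxy)chroman-6-yl]-3-[4-(methoxymethoxy)phenyl]prop-2-en-1-one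
Product: 17 (E)-3-(4-hydroxyphenyl)-1-[(3R)-3,5,7-trihydroxy-2,2-dimethylchroman-6-yl]prop-2-en-1-one
Conditions: 3 M aq. HCl, MeOH, rt, dark; dilution with water and extraction, no basic wash
Reagents that add atoms: none
Why: Acid-catalysed acetal methanolysis and silyl ether solvolysis, the usual end game for MOM-protected 2',6'-dihydroxychalcones; room temperature and a work-up that never turns basic hold back oxa-Michael closure to the flavanone, and the C3 carbinol is not ionised under these conditions.

**Compound list**
1 | 2,4,6-trihydroxybenzaldehyde | O=Cc1c(O)cc(O)cc1O | starting material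
2 | 2-hydroxy-4,6-bis(methoxymethoxy)benzaldehyde | O=Cc1c(O)cc(OCOC)cc1OCOC | intermediate
3 | 2-(hydroxymethyl)-3,5-bis(methoxymethoxy)phenol | OCc1c(O)cc(OCOC)cc1OCOC | intermediate
4 | 2-methylprop-1-enylmagnesium bromide | CC(C)=C[Mg]Br | starting material
5 | benzylchlorodimethylsilane | C[Si](C)(Cl)Cc1ccccc1 | starting material
6 | benzyldimethyl(2-methylprop-1-enyl)silane | CC(C)=C[Si](C)(C)Cc1ccccc1 | intermediate
7 | 3,5-bis(methoxymethoxy)-6-methylidenecyclohexa-2,4-dien-1-one (o-quinone methide, not isolated) | C=C1C(=O)C=C(OCOC)C=C1OCOC | intermediate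
8 | benzyl[(3R)-5,7-bis(methoxymethoxy)-2,2-dimethylchroman-3-yl]dimethylsilane | CC1(C)Oc2cc(OCOC)cc(OCOC)c2C[C@H]1[Si](C)(C)Cc1ccccc1 | intermediate
9 | [(3R)-5,7-bis(methoxymethoxy)-2,2-dimethylchroman-3-yl]dimethylsilanol (not isolated) | CC1(C)Oc2cc(OCOC)cc(OCOC)c2C[C@H]1[Si](C)(C)O | intermediate
10 | (3R)-5,7-bis(methoxymethoxy)-2,2-dimethylchroman-3-ol | CC1(C)Oc2cc(OCOC)cc(OCOC)c2C[C@H]1O | intermediate
11 | [(3R)-5,7-bis(methoxymethoxy)-2,2-dimethylchroman-3-yl]oxy(triethyl)silane | CC1(C)Oc2cc(OCOC)cc(OCOC)c2C[C@H]1O[Si](CC)(CC)CC | intermediate
12 | 4-(methoxymethoxy)benzaldehyde | COCOc1ccc(C=O)cc1 | starting material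
13 | diethyl {2-[methoxy(methyl)amino]-2-oxoethyl}phosphonate | CCOP(=O)(CC(=O)N(C)OC)OCC | starting material
14 | (E)-N-methoxy-3-[4-(methoxymethoxy)phenyl]-N-methylprop-2-enamide | COCOc1ccc(/C=C/C(=O)N(C)OC)cc1 | intermediate
15 | [(3R)-5,7-bis(methoxymethoxy)-2,2-dimethyl-3-(triethylsilyloxy)chroman-6-yl]lithium (not isolated) | CC1(C)Oc2cc(OCOC)c([Li])c(OCOC)c2C[C@H]1O[Si](CC)(CC)CC | intermediate
16 | (E)-1-[(3R)-5,7-bis(methoxymethoxy)-2,2-dimethyl-3-(triethylsilyloxy)chroman-6-yl]-3-[4-(methoxymethoxy)phenyl]prop-2-en-1-one | CC1(C)Oc2cc(OCOC)c(C(=O)/C=C/c3ccc(OCOC)cc3)c(OCOC)c2C[C@H]1O[Si](CC)(CC)CC | intermediate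
17 | (E)-3-(4-hydroxyphenyl)-1-[(3R)-3,5,7-trihydroxy-2,2-dimethylchroman-6-yl]prop-2-en-1-one | CC1(C)Oc2cc(O)c(C(=O)/C=C/c3ccc(O)cc3)c(O)c2C[C@H]1O | target

Total step count: 9.
Longest linear sequence: 7 steps (1, 2, 4, 5, 6, 8, 9) from 2,4,6-trihydroxybenzaldehyde.

**Steps most likely to fail**

**Step 4.**
- Risks: The hindered, weakly nucleophilic alkene may be outrun by Friedel–Crafts oligomerisation of the quinone methide with its own electron-rich ring. Silicon may be lost from the β-silyl cation. The acid may protodesilylate the alkene or strip a MOM group. Facial discrimination may also be poor.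
- Fallback (known chemistry throughout): it sets out from aldehyde 2 and Grignard reagent 4. Addition of 2.2 equiv of 4 (THF, 0 °C) should give racemic 2-(1-hydroxy-3-methylbut-2-enyl)-3,5-bis(methoxymethoxy)phenol F1. Warming with catalytic PPTS in toluene should remove water and close the ring by oxa-6π electrocyclisation to 5,7-bis(methoxymethoxy)-2,2-dimethyl-2H-chromene F2.
- Jacobsen–Katsuki epoxidation follows, using (R,R)-N,N'-bis(3,5-di-tert-butylsalicylidene)-1,2-cyclohexanediaminomanganese chloride, NaOCl and 4-phenylpyridine N-oxide in CH2Cl2 at 0 °C. It should give (3R,4R)-3,4-epoxy-5,7-bis(methoxymethoxy)-2,2-dimethylchroman F3.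
- LiAlH4 in THF delivers hydride to the benzylic C4 and leaves the C3–O bond intact. The sequence rejoins the route at chromanol 10.

**Step 5.**
- Risks: Fluoride or base may trigger β-elimination of the aryloxide, because the equatorial C3–Si bond lies anti to C2–O1 and a Peterson-type ring opening is possible. Migration from the hindered silicon may also be slow.
- Fallback: it sets out from silane 8 and replaces C–Si oxidation by alkene oxidation. The elimination is driven to completion on purpose (TBAF, THF, 60 °C, no peroxide) to give 2-(3-methylbut-2-enyl)-3,5-bis(methoxymethoxy)phenol F4.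
- DDQ in toluene then closes F4 oxidatively to chromene F2. The epoxidation to F3 and the hydride opening described for step 4 lead back to chromanol 10. In this case the manganese catalyst sets C3.

**Step 8.**
- Risks: Lithiation at C8 may compete. The hindered aryllithium may attack the N-methoxy group of the amide, destroying it. It may also add in conjugate fashion.
- Fallback: it sets out from silyl ether 11 and builds the enone by C=C formation. Aryllithium 15, generated as before, is transferred into excess acetic anhydride at −78 °C. This should give 1-[(3R)-5,7-bis(methoxymethoxy)-2,2-dimethyl-3-(triethylsilyloxy)chroman-6-yl]ethanone F5, a stage at which any C8 isomer can be removed.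
- Claisen–Schmidt condensation of F5 with aldehyde 12 (KOH, EtOH, rt) rejoins the route at protected chalcone 16.

**Further compounds**
F1 | step 4 | racemic 2-(1-hydroxy-3-methylbut-2-enyl)-3,5-bis(methoxymethoxy)phenol | CC(C)=CC(O)c1c(O)cc(OCOC)cc1OCOC
F2 | step 4 | 5,7-bis(methoxymethoxy)-2,2-dimethyl-2H-chromene | CC1(C)C=Cc2c(OCOC)cc(OCOC)cc2O1
F3 | step 4 | (3R,4R)-3,4-epoxy-5,7-bis(methoxymethoxy)-2,2-dimethylchroman | CC1(C)Oc2cc(OCOC)cc(OCOC)c2[C@H]3O[C@H]31
F4 | step 5 | 2-(3-methylbut-2-enyl)-3,5-bis(methoxymethoxy)phenol | CC(C)=CCc1c(O)cc(OCOC)cc1OCOC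
F5 | step 8 | 1-[(3R)-5,7-bis(methoxymethoxy)-2,2-dimethyl-3-(triethylsilyloxy)chroman-6-yl]ethanone | CC1(C)Oc2cc(OCOC)c(C(C)=O)c(OCOC)c2C[C@H]1O[Si](CC)(CC)CC
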